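The numbers in the tables come from a simulation from invented constants; scatter was added.

| setting | west | north-east | red | blue |
|---|---|---|---|---|
| G | 2.3 M | 2.3 M | 2.3 M | 2.3 M |
| D | 20 mM | 31 mM | 14 mM | 14 mM |
| Q | 1.5 mM | 1.5 mM | 1.5 mM | 1.5 mM |
| remark | run made earlier | run made earlier |  |  |
| time |  |  | 3.0 h | 2.0 h |

| run | time / h | Z / % | G / % |
|---|---|---|---|
| west | 0.833 | 23.1 | 76.9 |
| west | 2.00 | 42.5 | 57.1 |
| west | 2.50 | 47.2 | 52.2 |
| west | 4.00 | 59.4 | 41.0 |
| north-east | 0.833 | 32.4 | 67.7 |
| north-east | 2.00 | 54.0 | 46.0 |
| north-east | 2.50 | 59.1 | 40.8 |
| north-east | 4.00 | 68.5 | 31.2 |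

(standard deviation of a reading: 0.5 percentage points)

- the average divides the monomer in chains by the number of chains begun, living and dead together
- the earlier runs do not show the number of chains; that part of a forecast is a guess

- which of the two ends with the longer chains by the average number of monomer units in a chain (chains begun, living or dead) ("neither" if they lie within 10%) (red / blue / neither)
- average number of monomer units in a chain (chains begun, living or dead) at the end, red
- average number of monomer units in a chain (chains begun, living or dead) at the end, blue

What is left of D after Q has taken its share is my count of chains. I assume that Q removes D one for one up to the full charge of Q, an assumption the readings do not show. Red and blue hold 12.5 mM: the leftover n, charge of D minus charge of Q. West holds 18.5 mM and north-east 29.5 mM.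

Next comes conversion. Let y be the natural log of charged G over remaining G, per mM of leftover. At 2.0 h:

west 0.0303 mM⁻¹, north-east 0.0263 mM⁻¹

carried straight in n to blue: 0.0325 mM⁻¹, so my estimate of G reacted is 33.3%

No run has a reading at 3.0 h, so I replace the curve by its mean slope between the readings on either side:

west 0.0395 mM⁻¹, north-east 0.0334 mM⁻¹

carried to red: 0.0428 mM⁻¹, so my estimate of G reacted is 41.4%

Length is charged G times the fraction reacted, divided by n:

blue 61.4, red 76.2

The weak link is n, since no run shows chains. But red and blue carry the same n, so it cancels from their ratio, 1.24, which stands above the margin of 10%. Red is my choice. Counting D itself instead lowers both lengths by the factor 0.893.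

The forecast names red, with 70 for red and 56 for blue, both lower than mine, and states “Conversions are then about 34% and 43%”.

The flask gives red, with 79.7 for red and 62.3 for blue.

    G + D → X + Z (k = 0.140 M⁻¹ min⁻¹)
    G + X → Z + X, rate k2*[X]*[G] (k = 0.350 M⁻¹ min⁻¹)
    D → J (k = 0.00420 min⁻¹)
    D + Q → E (k = 580 M⁻¹ min⁻¹)
    2 X → L (k = 0.200 M⁻¹ min⁻¹)

Q is the limiting reagent of D + Q, its charge being less than that of D: blue ends with 0% of it, and E stands at 0.00150 M, equal to the charge of Q. Blue's Z of 33.4%, divided by n, gives 61.4 beside the flask's 62.3. A neighbour of blue, with Q raised to 0.0060 M and the same time, has a leftover of 8.00 mM. Its Z reaches 24.4%, so the same division gives 70.2. Its length in the flask is 71.1.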